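Remarks. Locants C1–C15 are those of the target (C1–C10 ring, C11–C13 on C7, C14 on C10, C15 on C4) and are kept for every intermediate; systematic names of monocyclic compounds use their own ring locants. TBS = tert-butyldimethylsilyl, TES = triethylsilyl, Ms = methanesulfonyl.

## Analysis of the target

The target is a germacranolide: a cyclodeca-1(10),4-diene (C1–C10) with an α-methylene-γ-butyrolactone trans-fused across C7–C8 (C11=C13, C12 carbonyl, lactone oxygen on C8). It carries a free secondary allylic hydroxyl at C6 and, on C15, the ester of (2E)-2-(acetoxymethyl)but-2-enoic acid. Both ring alkenes are trisubstituted: C1=C10 is E, and in C4=C5 the ring carbons C3 and C6 are on opposite sides (Z by the sequence rule only because C15 bears oxygen), so C15 and C6 are cis. The three stereocentres are contiguous (6R,7S,8S): O6 and O8 lie on one face of the ring and the C7–C11 bond on the other, so H6/H7 and H7/H8 are both anti. Sensitive points are the exocyclic enoate (a Michael acceptor), the C6 hydroxyl (it can translactonise to the 6,12-olide under base), the allylic acetate of the side chain (open to SN2′ attack by nucleophilic amines and phosphines) and the 1(10),4-diene (transannular cyclisation under strong acid). The difficulty lies in a ten-membered ring with two geometrically defined trisubstituted alkenes, in three oxygen functions (O6, O8, O15) that must be told apart, and in a labile acyl group that has to come last. The feature used here is that C6, the carbinol carbon, and C10, the methyl-bearing alkene carbon, are 1,5-related through C7–C8–C9. A bond between them turns the ten-membered ring into a cyclopentane (C6–C7–C8–C9–C10) fused to a cycloheptane (C10–C1–C2–C3–C4–C5–C6), in which the C6 oxygen is a tertiary alkoxide 1,3 to a leaving group on C1.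

## Retrosynthetic reasoning

The C15–O acyl bond is cut first, giving diol 32 and acid 38. The side chain is the most fragile part of the molecule, so it is added last; forward, the primary allylic hydroxyl of 32 must be acylated in the presence of the hindered secondary C6 hydroxyl. Acid 38 is traced through 37, 36 and 35 to 33 and 34: an aldehyde–acrylate coupling, acetylation, allylic transposition of the acetate to the (E)-alkene and ester cleavage.

Next the C11=C13 methylene and the C12–O8 lactone bond are cut (32 from 31, 31 from 28, 28 from 25). The methylene is added by aminomethylation and elimination of the lactone enolate, and the lactone by oxidation of the C8,C12-diol 25. While the enolate is made, O6 and O15 must be masked, or O6 would take part in lactonisation and translactonisation. Because they are cis across C4=C5, one isopropylidene acetal (24, from diol 23) covers both and is orthogonal to the silyl ethers on O8 and O12.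

Diol 23 is taken back to enone 22 (C6 carbinol from the ketone by 1,2-hydride addition) and 22 to the β,γ-epoxy ketone 21. Cutting here means C4=C5 and the free O15 arise together when the C5 enolate expels the epoxide oxygen, so neither alkene nor hydroxyl needs a separate construction.

The key disconnection reconnects C6 to C10: ketone 21 comes from hydroazulenol mesylate 19. The ten-membered ring is then opened from a bicycle and not closed from a chain, and the E geometry of C1=C10 follows from the relative configuration of C1 and C10 in 19. Forward, the C6 alkoxide has to push out the C1 mesylate with cleavage of the shared bond.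

Bicycle 19 is simplified to alkene 18 (epoxide from the exocyclic C4=C15 alkene, guided by the C6 hydroxyl) and 18 to the monocyclic ketone 17 by cutting C5–C6. Forward, an allylsilane tethered to C10 adds to the C6 ketone; this closes the seven-membered ring, makes the tertiary alcohol cis to the C10 methyl and leaves the C4 methylidene group.

Ketone 17 is the mesylate of 16. The C1 carbinol of 16 comes from diketone 15 by reduction of the side-chain carbonyl, the C10 methyl from alkylation of 14, and the C10–C1 bond from acylation of the enolate of 10 with amide 13. Acylation before methylation lets the second substituent enter at the doubly activated carbon under weak base, so the C7 proton next to the β-silyloxy group is never removed. Amide 13 is cut at C2–C3 into 11 and 12.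

Cyclopentanone 10 carries the only stereocentres that reach the target (C7, C8). It is taken back through 9 to enone 7 by cutting the C8–O bond (enantioselective conjugate borylation, then oxidation, with C7 settling trans). Enone 7 comes from vinylogous ester 5 by carbonyl transposition, and 5 through 4 from 1 and 2.

## Alternatives that were turned down

Alternative 1: The cut is at C4=C5 with O6 acylated by a C15 carboxyl. The eleven-membered macrolactone A1 (C4 methylidene, C6 vinyl) would be treated with second-generation Grubbs catalyst to give A2, closing the butenolide and the ten-membered carbocycle with loss of ethylene.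
- For: the butenolide forces C15 and C6 to be cis, which is exactly the C4=C5 geometry of the target. On this point it is stronger than the chosen route, where that geometry rests on the course of an elimination. C6 is set before ring closure and C13 is already in place.
- Against: the reacting alkenes are a 1,1-disubstituted, electron-poor acrylate and a vinyl group on an acyloxy-bearing carbon. They must form a trisubstituted alkene while closing a strained, bridged ten-membered ring. C1=C10 and C11=C13 can also enter the catalytic cycle. A1 needs a macrolactonisation of its own, and E-C1=C10 has to be made by olefination in an open chain. Afterwards C15 is at the acid level and must be reduced and O6/O15 differentiated again.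
- Comparison: the chosen route is longer before the key step, but it sets E-C1=C10 stereospecifically and forms the ring without any cyclisation entropy.

Alternative 2: The cut is at C5–C6. Aldehyde A3, with the trans-fused lactone already present and a C5 alkenyl iodide, would be cyclised with CrCl2 and catalytic NiCl2 to the ten-membered allylic alcohol A4.
- For: it is convergent and short, the lactone is in place, the iodide geometry passes into C4=C5, and only methylenation and the C15 ester remain. On step economy it is stronger than the chosen route.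
- Against: it is a direct ten-membered closure at high dilution against transannular strain. The C6 configuration is decided in the cyclisation with no element that secures it. The C6 aldehyde sits on C7, α to a stereocentre and β to the lactone oxygen on C8, so epimerisation and β-elimination with lactone opening threaten both its preparation and the slow cyclisation.
- Comparison: the chosen route gives no better control at C6 (it also relies on a late reduction). What it offers is ring formation by bond cleavage and an alkene geometry fixed by stereoelectronics.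

Alternative 3: The cut is at C6–C7. The thirteen-membered cyclic diallyl ether A5 would be lithiated at C6 with n-BuLi, and the [2,3]-Wittig shift would form C6–C7, release the C6 alkoxide and the C11=C13 methylene, and contract the ring to A6.
- For: one step makes a C–C bond, two stereocentres, the free C6 hydroxyl and the exocyclic methylene, and contraction from a thirteen-membered ring is easier than direct closure. At the lactone end it is stronger than the chosen route, which needs a separate methylenation.
- Against: lithiation must choose C6 over C13 (both are α-oxy and allylic), and [1,2]-shift and elimination compete. The C6/C7 and C7/C8 relationships depend on the C7=C11 geometry and on the folding of a large-ring transition state, with the C8 silyloxy group in an allylic position. A5 needs a macro-etherification, and both trisubstituted ring alkenes must be built with control in an open chain.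
- Comparison: the chosen route sets C7/C8 on a cyclopentanone by catalyst and thermodynamic control and C1=C10 by fragmentation, at the cost of more steps after the ring is formed.

Key step: step 13

Assumption 1: in step 4 whichever ligand antipode delivers boron to the enone face that gives 8S is used.
Assumption 2: in step 8 methyl iodide is taken to enter anti to the C8 silyloxy group; the C10 epimer, if formed, carries the same C7 and C8 centres and, since C1, C4, C6 and C10 all become trigonal by step 14, would converge on the same enone 22.

## Route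

Step 1
Reactants: 1 cyclopentane-1,3-dione; 2 (tert-butyldimethylsilyloxy)acetaldehyde
Product: 4 2-[2-(TBSO)ethyl]cyclopentane-1,3-dione, via alkylidene dione 3 (not isolated)
Conditions: diethyl 2,6-dimethyl-1,4-dihydropyridine-3,5-dicarboxylate (1.0 equiv), (S)-proline (10 mol%), CH2Cl2, rt
Reagents that add atoms: none
Why: Knoevenagel condensation gives the alkylidene dione 3, which the dihydropyridine reduces by conjugate hydride transfer as it forms; this reductive alkylation avoids the O-alkylation that alkyl halides give with 1,3-diones. No stereocentre is formed.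

Step 2
Reactants: 4 2-[2-(TBSO)ethyl]cyclopentane-1,3-dione
Product: 5 3-methoxy-2-[2-(TBSO)ethyl]cyclopent-2-en-1-one
Conditions: Me2SO4, K2CO3, acetone, rt
Reagents that add atoms: dimethyl sulfate, COS(=O)(=O)OC
Why: O-Alkylation of the enolised dione by a hard electrophile gives the vinylogous ester; the dione is symmetric, so only one enol ether can form, and the non-acidic conditions keep the silyl ether.

Step 3
Reactants: 5 3-methoxy-2-[2-(TBSO)ethyl]cyclopent-2-en-1-one
Product: 7 2-[2-(TBSO)ethyl]cyclopent-2-en-1-one, via allylic alcohol 6 (not isolated)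
Conditions: i-Bu2AlH, toluene, −78 °C; then 0.5 M aq. oxalic acid, 0 °C
Reagents that add atoms: water, O
Why: Stork–Danheiser transposition: 1,2-reduction of the vinylogous ester carbonyl, then acid-induced loss of water and hydrolysis of the methoxyallyl cation move the carbonyl to the former enol-ether carbon and leave the 2-alkylcyclopentenone. The weak acid spares the primary silyl ether.

Step 4
Reactants: 7 2-[2-(TBSO)ethyl]cyclopent-2-en-1-one
Product: 9 (2R,3S)-3-hydroxy-2-[2-(TBSO)ethyl]cyclopentan-1-one, via boronate 8 (not isolated)
Conditions: CuCl (5 mol%), NaOt-Bu (10 mol%), 1-[2-(diphenylphosphino)ferrocenyl]ethyldicyclohexylphosphine (Josiphos, 6 mol%, the antipode that furnishes 9), B2pin2, MeOH, THF, rt; then NaBO3·4H2O, THF/H2O, rt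
Reagents that add atoms: sodium perborate, [Na+].[Na+].O[B-]1(O)OO[B-](O)(O)OO1
Why: Copper-catalysed enantioselective conjugate borylation of a cyclic enone: the phosphine-bound copper boryl adds to C8 on one enantioface, and protonation under the alkoxide conditions lets C7 settle trans to boron. Perborate then replaces boron by oxygen with retention, which sets C8 (S) and C7 (R), the only stereocentres that are carried to the target.

Step 5
Reactants: 9 (2R,3S)-3-hydroxy-2-[2-(TBSO)ethyl]cyclopentan-1-one
Product: 10 (2R,3S)-3-(TBSO)-2-[2-(TBSO)ethyl]cyclopentan-1-one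
Conditions: TBSCl, imidazole, DMF, 0 °C to rt
Reagents that add atoms: tert-butyldimethylsilyl chloride, CC(C)(C)[Si](C)(C)Cl
Why: Silylation of the secondary hydroxyl under weakly basic conditions, which do not dehydrate the β-hydroxy ketone or epimerise C7.

Step 6
Reactants: 11 N-methoxy-N-methylacetamide; 12 2-(chloromethyl)allyltrimethylsilane
Product: 13 N-methoxy-N-methyl-4-[(trimethylsilyl)methyl]pent-4-enamide
Conditions: LiN(i-Pr)2, THF, −78 °C; then 12, NaI (10 mol%), −78 to −30 °C
Reagents that add atoms: none
Why: Alkylation of the amide lithium enolate by the allylic halide (SN2, helped by in situ iodide exchange) joins C2 to C3; the allylsilane is untouched, and the N-methoxy-N-methylamide is the acyl donor for step 7.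

Step 7
Reactants: 10 (2R,3S)-3-(TBSO)-2-[2-(TBSO)ethyl]cyclopentan-1-one; 13 N-methoxy-N-methyl-4-[(trimethylsilyl)methyl]pent-4-enamide
Product: 14 (2R,3S)-3-(TBSO)-2-[2-(TBSO)ethyl]-5-{4-[(trimethylsilyl)methyl]pent-4-enoyl}cyclopentan-1-one (C10 epimers and enol forms)
Conditions: LiN(i-Pr)2 (1.1 equiv), THF, −78 °C; then 13, −78 to −30 °C; aq. NH4Cl
Reagents that add atoms: none
Why: Kinetic deprotonation takes the unhindered C10 methylene and not the C7 methine next to the silyloxy-bearing carbon. C-Acylation of this enolate by the N-methoxy-N-methylamide stops at the chelated tetrahedral adduct, which gives the 1,3-diketone on work-up and forms the C10–C1 bond.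

Step 8
Reactants: 14 (2R,3S)-3-(TBSO)-2-[2-(TBSO)ethyl]-5-{4-[(trimethylsilyl)methyl]pent-4-enoyl}cyclopentan-1-one
Product: 15 (2S,4S,5R)-4-(TBSO)-5-[2-(TBSO)ethyl]-2-methyl-2-{4-[(trimethylsilyl)methyl]pent-4-enoyl}cyclopentan-1-one
Conditions: MeI, K2CO3, acetone, rt
Reagents that add atoms: methyl iodide, CI
Why: C-Alkylation of the stabilised enolate of a 2-acylcycloalkanone, the only position that carbonate can deprotonate, creates the quaternary C10 without forming the C7 enolate, so the β-silyloxy group is not eliminated. Methyl iodide is expected to approach anti to the C8 silyloxy group (10S; see assumption 2).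

Step 9
Reactants: 15 (2S,4S,5R)-4-(TBSO)-5-[2-(TBSO)ethyl]-2-methyl-2-{4-[(trimethylsilyl)methyl]pent-4-enoyl}cyclopentan-1-one
Product: 16 (2S,4S,5R)-4-(TBSO)-5-[2-(TBSO)ethyl]-2-[(1R)-1-hydroxy-4-[(trimethylsilyl)methyl]pent-4-en-1-yl]-2-methylcyclopentan-1-one
Conditions: Zn(BH4)2, Et2O, −40 to −20 °C; aq. NH4Cl
Reagents that add atoms: none
Why: Chelation-controlled reduction of a 2,2-disubstituted 1,3-diketone: the side-chain carbonyl C1 is less hindered than the ring ketone C6 (flanked by C10 and C7) and is reduced first within the six-membered zinc chelate. Hydride is delivered to the chelate face that carries the C14 methyl, the other face being covered by the C9–C8 ring segment and its silyloxy group; this puts O1 anti to C14 along C6–C10–C1–C2 (1R), the arrangement that becomes cis on the seven-membered ring.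

Step 10
Reactants: 16 (2S,4S,5R)-4-(TBSO)-5-[2-(TBSO)ethyl]-2-[(1R)-1-hydroxy-4-[(trimethylsilyl)methyl]pent-4-en-1-yl]-2-methylcyclopentan-1-one
Product: 17 (1R)-1-[(1S,3R,4S)-4-(TBSO)-3-[2-(TBSO)ethyl]-1-methyl-2-oxocyclopentyl]-4-[(trimethylsilyl)methyl]pent-4-en-1-yl methanesulfonate
Conditions: MsCl, Et3N, CH2Cl2, −10 °C
Reagents that add atoms: methanesulfonyl chloride, CS(=O)(=O)Cl
Why: Sulfonylation of the secondary alcohol with retention at C1; C10 is quaternary, so the β-mesyloxy ketone cannot eliminate towards the carbonyl, and the neopentyl-type mesylate is inert to the next two steps.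

Step 11
Reactants: 17 (1R)-1-[(1S,3R,4S)-4-(TBSO)-3-[2-(TBSO)ethyl]-1-methyl-2-oxocyclopentyl]-4-[(trimethylsilyl)methyl]pent-4-en-1-yl methanesulfonate
Product: 18 cis-fused hydroazulenol (fusion bond C6–C10) with C4 methylidene, C1 OMs, C6 OH, C10 methyl, C7 2-(TBSO)ethyl and C8 OTBS; 1R,6R,7R,8S,10S
Conditions: TiCl4 (1.2 equiv), CH2Cl2, −78 °C; aq. NaHCO3 at −78 °C
Reagents that add atoms: none
Why: Intramolecular Hosomi–Sakurai reaction: TiCl4 activates the C6 ketone and the allylsilane attacks through its methylene terminus C5, closing the seven-membered ring with loss of the silyl group and formation of the exocyclic C4=C15 alkene. The tether hangs from C10 and can reach only one face of the carbonyl, which is also the face anti to the C7 side chain, so the new hydroxyl is cis to the C10 methyl (6R, cis fusion).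

Step 12
Reactants: 18 cis-fused hydroazulenol with C4 methylidene
Product: 19 cis-fused hydroazulenol mesylate with C4 spiro-epoxide (C15H2–O), C6 OH, C10 methyl, C1 OMs, C7 2-(TBSO)ethyl and C8 OTBS; 1R,4S,6R,7R,8S,10S; OH, methyl, OMs, epoxide oxygen and the C7 chain on one face, C8 OTBS on the other
Conditions: VO(acac)2 (5 mol%), t-BuOOH, CH2Cl2, 0 °C to rt
Reagents that add atoms: tert-butyl hydroperoxide, CC(C)(C)OO
Why: Vanadium-catalysed hydroxyl-directed epoxidation: the tertiary C6 hydroxyl binds the metal peroxide and delivers oxygen to the homoallylic C4=C15 alkene, the only alkene present, on its own face. The C4 configuration is of no later consequence, and the mesylate and silyl ethers are inert.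

Step 13
Reactants: 19 cis-fused hydroazulenol mesylate with C4 spiro-epoxide
Product: 21 ten-membered (E)-cyclodec-1(10)-en-6-one with C4 spiro-epoxide, C7 2-(TBSO)ethyl and C8 OTBS; 4S,7R,8S, via potassium alkoxide 20 (not isolated)
Conditions: KN(SiMe3)2 (1.0 equiv), THF, −78 to 0 °C
Reagents that add atoms: none
Why: KN(SiMe3)2 deprotonates the tertiary C6 hydroxyl to give potassium alkoxide 20. In 20 the oxygen lone pair pushes into the C6–C10 bond, which lies anti-periplanar to the C1–OMs bond, and the O–C6–C10–C1–OMs array collapses in one concerted heterolysis to the C6 ketone, the C1=C10 alkene and mesylate. The closest known reaction type is the Grob (Wharton) fragmentation of bicyclic 1,3-diol monosulfonates to (E)-cycloalkenones, applied here to a cis-fused five-seven bicycle. No ring is closed by bond formation: the ten-membered ring appears by cleavage of the bond shared by the five- and seven-membered rings, so no cyclisation mode and no macrocyclisation entropy apply. No stereocentre is created (C1, C6 and C10 become trigonal; C4, C7 and C8 are untouched); the stereochemical output is the alkene geometry, fixed by the substrate: the mesylate is cis to the C10 methyl on the seven-membered ring, so with C1–O anti to C6–C10 the C2 carbon is anti to C9 and the alkene must be E. Chemoselectivity is needed against displacement of the mesylate by the alkoxide (oxetane), attack of the alkoxide on the spiro-epoxide and enolisation of the product; the anti-periplanar alignment, the unfavourable four-membered and endo five-membered geometries of those attacks, and exactly one equivalent of base at low temperature, which leaves a neutral ketone, secure it.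

Step 14
Reactants: 21 ten-membered (E)-cyclodecenone with C4 spiro-epoxide
Product: 22 (1(10)E,4Z)-cyclodeca-1(10),4-dien-6-one with C15 hydroxymethyl on C4, C7 2-(TBSO)ethyl and C8 OTBS; 7R,8S
Conditions: 1,8-diazabicyclo[5.4.0]undec-7-ene (0.2 equiv), CH2Cl2, 0 °C
Reagents that add atoms: none
Why: E1cB opening of a β,γ-epoxy ketone: the amidine removes the acidic C5 proton and the enolate expels the epoxide oxygen from C4, giving the conjugated C4=C5 enone and the C15 hydroxyl. The isomer with C15 and C6 cis (C3 anti to C6) is expected, because it follows from the transoid C3–C4–C5–C6 arrangement of the ring and is the only one that can close reversibly to the O15–C6 hemiketal.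

Step 15
Reactants: 22 cyclodeca-1(10),4-dien-6-one with C15 hydroxymethyl
Product: 23 (1(10)E,4Z)-cyclodeca-1(10),4-diene-6,15-diol with C7 2-(TBSO)ethyl and C8 OTBS; 6R,7S,8S
Conditions: NaBH4, CeCl3·7H2O, MeOH, −78 °C
Reagents that add atoms: none
Why: Luche 1,2-reduction of the enone, drawn from the open hydroxy-ketone tautomer. The small hydride is expected to add from the outer β side of the C6 carbonyl in the crown conformation of the (E,E)-type diene and so give the pseudo-equatorial 6α-alcohol (6R, H6 anti to H7); this facial selectivity is the least secure stereochemical point after the key step.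

Step 16
Reactants: 23 cyclodecadiene-6,15-diol
Product: 24 6,15-O-isopropylidene acetal of 23 (seven-membered 1,3-dioxepine across C4=C5); 6R,7S,8S
Conditions: Me2C(OMe)2, pyridinium p-toluenesulfonate (cat.), CH2Cl2, 0 °C to rt
Reagents that add atoms: 2,2-dimethoxypropane, COC(C)(C)OC
Why: The cis-disposed allylic 1,4-diol closes to the isopropylidene acetal under mild acid catalysis, too weak to protonate the diene; one group masks O6 and O15 and survives fluoride, oxidation and lithium amide.

Step 17
Reactants: 24 6,15-O-isopropylidene acetal
Product: 25 8,12-diol (C7 2-hydroxyethyl, C8 OH) with the 6,15-acetal; 6R,7R,8S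
Conditions: Bu4NF, THF, 0 °C to rt; aq. NH4Cl
Reagents that add atoms: none
Why: Fluoride cleaves both silyl ethers (Si–F bond formation) and leaves the acetal and the alkenes untouched; this frees exactly the two hydroxyls that form the lactone.

Step 18
Reactants: 25 8,12-diol with the 6,15-acetal
Product: 28 trans-fused 8,12-lactone (γ-butyrolactone across C7–C8) with the 6,15-acetal; 6R,7R,8S, via hydroxy aldehyde 26 (not isolated), via lactol 27 (not isolated)
Conditions: (2,2,6,6-tetramethylpiperidin-1-yl)oxyl (20 mol%), PhI(OAc)2 (2.5 equiv), NaHCO3, CH2Cl2, rt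
Reagents that add atoms: none
Why: Oxoammonium oxidation takes the primary C12 alcohol to aldehyde 26, which closes with O8 to lactol 27; the lactol is oxidised on to the lactone faster than the secondary C8 hydroxyl alone. O6 is masked, so only the 8,12-olide can form, and its trans fusion is fixed by C7 and C8.

Step 19
Reactants: 28 trans-fused 8,12-lactone with the 6,15-acetal
Product: 31 α-methylene lactone (C11=C13) with the 6,15-acetal; 6R,7R,8S, via Mannich base 29 (not isolated), via ammonium iodide 30 (not isolated)
Conditions: LiN(i-Pr)2, THF, −78 °C; CH2=NMe2+ I−, −78 to 0 °C; then MeI, MeOH, rt; then aq. NaHCO3, CH2Cl2, rt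
Reagents that add atoms: dimethyl(methylidene)ammonium iodide, C=[N+](C)C.[I-]
Why: Eschenmoser methylenation: the lactone enolate is aminomethylated at C11, and quaternisation followed by mild-base elimination of trimethylamine gives the exocyclic enoate. No leaving group sits β to the enolate carbon and O6 is masked, so neither elimination nor translactonisation can occur.

Step 20
Reactants: 31 α-methylene lactone with the 6,15-acetal
Product: 32 6,15-diol: (1(10)E,4Z)-6-hydroxy-4-(hydroxymethyl)-10-methyl α-methylene 8,12-lactone; 6R,7S,8S
Conditions: AcOH/THF/H2O (3:1:1), rt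
Reagents that add atoms: none
Why: Hydrolysis of the strained seven-membered isopropylidene acetal under weak acid, which does not add to the enoate, open the lactone or protonate the diene.

Step 21
Reactants: 33 tert-butyl acrylate; 34 acetaldehyde
Product: 35 tert-butyl 3-hydroxy-2-methylidenebutanoate (racemic)
Conditions: 1,4-diazabicyclo[2.2.2]octane (0.3 equiv), 1,4-dioxane/H2O, rt
Reagents that add atoms: none
Why: Morita–Baylis–Hillman reaction: conjugate addition of the amine to the acrylate, aldol addition to acetaldehyde and elimination of the amine; the carbinol centre is lost in step 23.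

Step 22
Reactants: 35 tert-butyl 3-hydroxy-2-methylidenebutanoate
Product: 36 tert-butyl 3-acetoxy-2-methylidenebutanoate
Conditions: Ac2O, pyridine, 4-(dimethylamino)pyridine (cat.), CH2Cl2, 0 °C
Reagents that add atoms: acetic anhydride, CC(=O)OC(C)=O
Why: Standard acetylation of the secondary allylic alcohol.

Step 23
Reactants: 36 tert-butyl 3-acetoxy-2-methylidenebutanoate
Product: 37 tert-butyl (2E)-2-(acetoxymethyl)but-2-enoate
Conditions: 1,4-diazabicyclo[2.2.2]octane (0.2 equiv), THF, reflux
Reagents that add atoms: none
Why: Amine-catalysed allylic transposition: SN2′ addition of the amine expels acetate, which returns at the primary carbon; the more substituted conjugated alkene with the methyl trans to the ester (E) is the thermodynamic product.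

Step 24
Reactants: 37 tert-butyl (2E)-2-(acetoxymethyl)but-2-enoate
Product: 38 (2E)-2-(acetoxymethyl)but-2-enoic acid
Conditions: CF3CO2H, CH2Cl2, 0 °C to rt
Reagents that add atoms: none
Why: Acidolysis of the tert-butyl ester through the tert-butyl cation leaves the acetate and the alkene geometry intact, which a basic hydrolysis would not.

Step 25
Reactants: 32 6,15-diol with α-methylene 8,12-lactone; 38 (2E)-2-(acetoxymethyl)but-2-enoic acid
Product: 40 CNP0184624.1, the 15-[(2E)-2-(acetoxymethyl)but-2-enoate] of 32; 1(10)E,4Z,6R,7S,8S, via acid chloride 39 (not isolated)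
Conditions: 38, (COCl)2, DMF (cat.), CH2Cl2, 0 °C to rt; then 32, 2,4,6-trimethylpyridine, CH2Cl2, −40 to 0 °C
Reagents that add atoms: none
Why: Acylation of the primary allylic C15 hydroxyl by the acid chloride with a hindered, non-nucleophilic pyridine base; the secondary C6 hydroxyl, flanked by C7 and the ring, reacts more slowly. No nucleophilic catalyst is present that could attack the allylic acetate in an SN2′ sense or add to the enoate.

## Compound list

1 | cyclopentane-1,3-dione | O=C1CCC(=O)C1 | starting material
2 | (tert-butyldimethylsilyloxy)acetaldehyde | O=CCO[Si](C)(C)C(C)(C)C | starting material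
3 | 2-[2-(TBSO)ethylidene]cyclopentane-1,3-dione | O=C1CCC(=O)C1=CCO[Si](C)(C)C(C)(C)C | intermediate
4 | 2-[2-(TBSO)ethyl]cyclopentane-1,3-dione | O=C1CCC(=O)C1CCO[Si](C)(C)C(C)(C)C | intermediate
5 | 3-methoxy-2-[2-(TBSO)ethyl]cyclopent-2-en-1-one | COC1=C(CCO[Si](C)(C)C(C)(C)C)C(=O)CC1 | intermediate
6 | 3-methoxy-2-[2-(TBSO)ethyl]cyclopent-2-en-1-ol (racemic) | COC1=C(CCO[Si](C)(C)C(C)(C)C)C(O)CC1 | intermediate
7 | 2-[2-(TBSO)ethyl]cyclopent-2-en-1-one | O=C1CCC=C1CCO[Si](C)(C)C(C)(C)C | intermediate
8 | (2R,3S)-2-[2-(TBSO)ethyl]-3-(4,4,5,5-tetramethyl-1,3,2-dioxaborolan-2-yl)cyclopentan-1-one | O=C1[C@H](CCO[Si](C)(C)C(C)(C)C)[C@@H](B2OC(C)(C)C(C)(C)O2)CC1 | intermediate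
9 | (2R,3S)-3-hydroxy-2-[2-(TBSO)ethyl]cyclopentan-1-one | O=C1[C@H](CCO[Si](C)(C)C(C)(C)C)[C@@H](O)CC1 | intermediate
10 | (2R,3S)-3-(TBSO)-2-[2-(TBSO)ethyl]cyclopentan-1-one | O=C1[C@H](CCO[Si](C)(C)C(C)(C)C)[C@@H](O[Si](C)(C)C(C)(C)C)CC1 | intermediate
11 | N-methoxy-N-methylacetamide | CC(=O)N(C)OC | starting material
12 | 2-(chloromethyl)allyltrimethylsilane | C=C(CCl)C[Si](C)(C)C | starting material
13 | N-methoxy-N-methyl-4-[(trimethylsilyl)methyl]pent-4-enamide | CON(C)C(=O)CCC(=C)C[Si](C)(C)C | intermediate
14 | (2R,3S)-3-(TBSO)-2-[2-(TBSO)ethyl]-5-{4-[(trimethylsilyl)methyl]pent-4-enoyl}cyclopentan-1-one (C10 not defined) | O=C1[C@H](CCO[Si](C)(C)C(C)(C)C)[C@@H](O[Si](C)(C)C(C)(C)C)CC1C(=O)CCC(=C)C[Si](C)(C)C | intermediate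
15 | (2S,4S,5R)-4-(TBSO)-5-[2-(TBSO)ethyl]-2-methyl-2-{4-[(trimethylsilyl)methyl]pent-4-enoyl}cyclopentan-1-one | O=C1[C@H](CCO[Si](C)(C)C(C)(C)C)[C@@H](O[Si](C)(C)C(C)(C)C)C[C@@]1(C)C(=O)CCC(=C)C[Si](C)(C)C | intermediate
16 | (2S,4S,5R)-4-(TBSO)-5-[2-(TBSO)ethyl]-2-[(1R)-1-hydroxy-4-[(trimethylsilyl)methyl]pent-4-en-1-yl]-2-methylcyclopentan-1-one | O=C1[C@H](CCO[Si](C)(C)C(C)(C)C)[C@@H](O[Si](C)(C)C(C)(C)C)C[C@@]1(C)[C@H](O)CCC(=C)C[Si](C)(C)C | intermediate
17 | (1R)-1-[(1S,3R,4S)-4-(TBSO)-3-[2-(TBSO)ethyl]-1-methyl-2-oxocyclopentyl]-4-[(trimethylsilyl)methyl]pent-4-en-1-yl methanesulfonate | O=C1[C@H](CCO[Si](C)(C)C(C)(C)C)[C@@H](O[Si](C)(C)C(C)(C)C)C[C@@]1(C)[C@H](OS(C)(=O)=O)CCC(=C)C[Si](C)(C)C | intermediate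
18 | cis-fused hydroazulenol mesylate with C4 methylidene (1R,6R,7R,8S,10S) | C[C@@]12C[C@H](O[Si](C)(C)C(C)(C)C)[C@@H](CCO[Si](C)(C)C(C)(C)C)[C@]1(O)CC(=C)CC[C@H]2OS(C)(=O)=O | intermediate
19 | cis-fused hydroazulenol mesylate with C4 spiro-epoxide (1R,4S,6R,7R,8S,10S) | C[C@@]12C[C@H](O[Si](C)(C)C(C)(C)C)[C@@H](CCO[Si](C)(C)C(C)(C)C)[C@]1(O)C[C@]3(CO3)CC[C@H]2OS(C)(=O)=O | intermediate
20 | potassium C6 alkoxide of 19 | C[C@@]12C[C@H](O[Si](C)(C)C(C)(C)C)[C@@H](CCO[Si](C)(C)C(C)(C)C)[C@]1([O-])C[C@]3(CO3)CC[C@H]2OS(C)(=O)=O.[K+] | intermediate
21 | ten-membered (E)-cyclodec-1(10)-en-6-one with C4 spiro-epoxide, C7 2-(TBSO)ethyl, C8 OTBS (4S,7R,8S) | CC(C)(C)[Si](C)(C)OCC[C@@H]1[C@@H](O[Si](C)(C)C(C)(C)C)C/C(C)=C/CC[C@@]2(CO2)CC1=O | intermediate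
22 | (1(10)E,4Z)-cyclodeca-1(10),4-dien-6-one with C4 hydroxymethyl, C7 2-(TBSO)ethyl, C8 OTBS (7R,8S) | CC(C)(C)[Si](C)(C)OCC[C@@H]1[C@@H](O[Si](C)(C)C(C)(C)C)C/C(C)=C/CC/C(CO)=C/C1=O | intermediate
23 | (1(10)E,4Z)-cyclodeca-1(10),4-diene-6,15-diol with C7 2-(TBSO)ethyl, C8 OTBS (6R,7S,8S) | CC(C)(C)[Si](C)(C)OCC[C@@H]1[C@@H](O[Si](C)(C)C(C)(C)C)C/C(C)=C/CC/C(CO)=C/[C@H]1O | intermediate
24 | 6,15-O-isopropylidene acetal of 23 (6R,7S,8S) | CC(C)(C)[Si](C)(C)OCC[C@@H]1[C@@H](O[Si](C)(C)C(C)(C)C)C/C(C)=C/CC/C2=C/[C@H]1OC(C)(C)OC2 | intermediate
25 | 8,12-diol with 6,15-O-isopropylidene acetal (6R,7R,8S) | OCC[C@@H]1[C@@H](O)C/C(C)=C/CC/C2=C/[C@H]1OC(C)(C)OC2 | intermediate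
26 | C12 aldehyde with free C8 hydroxyl and 6,15-acetal | O=CC[C@@H]1[C@@H](O)C/C(C)=C/CC/C2=C/[C@H]1OC(C)(C)OC2 | intermediate
27 | 8,12-lactol with 6,15-acetal (C12 not defined) | OC1C[C@@H]2[C@@H](O1)C/C(C)=C/CC/C3=C/[C@H]2OC(C)(C)OC3 | intermediate
28 | trans-fused 8,12-lactone with 6,15-acetal (6R,7R,8S) | O=C1C[C@@H]2[C@@H](O1)C/C(C)=C/CC/C3=C/[C@H]2OC(C)(C)OC3 | intermediate
29 | C11 (dimethylamino)methyl lactone with 6,15-acetal (C11 not defined) | CN(C)CC1C(=O)O[C@H]2C/C(C)=C/CC/C3=C/[C@@H](OC(C)(C)OC3)[C@H]12 | intermediate
30 | C11 (trimethylammonio)methyl lactone iodide with 6,15-acetal | C[N+](C)(C)CC1C(=O)O[C@H]2C/C(C)=C/CC/C3=C/[C@@H](OC(C)(C)OC3)[C@H]12.[I-] | intermediate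
31 | α-methylene 8,12-lactone with 6,15-acetal (6R,7R,8S) | C=C1C(=O)O[C@H]2C/C(C)=C/CC/C3=C/[C@@H](OC(C)(C)OC3)[C@H]12 | intermediate
32 | α-methylene 8,12-lactone 6,15-diol (1(10)E,4Z,6R,7S,8S) | C=C1C(=O)O[C@H]2C/C(C)=C/CC/C(CO)=C/[C@@H](O)[C@H]12 | intermediate
33 | tert-butyl acrylate | C=CC(=O)OC(C)(C)C | starting material
34 | acetaldehyde | CC=O | starting material
35 | tert-butyl 3-hydroxy-2-methylidenebutanoate (racemic) | CC(O)C(=C)C(=O)OC(C)(C)C | intermediate
36 | tert-butyl 3-acetoxy-2-methylidenebutanoate (racemic) | CC(OC(C)=O)C(=C)C(=O)OC(C)(C)C | intermediate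
37 | tert-butyl (2E)-2-(acetoxymethyl)but-2-enoate | CC(C)(C)OC(=O)/C(=C/C)COC(C)=O | intermediate
38 | (2E)-2-(acetoxymethyl)but-2-enoic acid | OC(=O)/C(=C/C)COC(C)=O | intermediate
39 | (2E)-2-(acetoxymethyl)but-2-enoyl chloride | ClC(=O)/C(=C/C)COC(C)=O | intermediate
40 | CNP0184624.1 (1(10)E,4Z,6R,7S,8S) | C=C1C(=O)O[C@H]2C/C(C)=C/CC/C(COC(=O)/C(=C/C)COC(C)=O)=C/[C@@H](O)[C@H]12 | target

## Step count and least certain steps

Total step count: 25. Longest linear sequence: 20 steps (steps 1–5, 7–20 and 25); step 6 and steps 21–24 are side branches.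

Step 13 (key step). The fragmentation may lose out to other reactions of the alkoxide if the flexible cis-fused bicycle does not hold the mesylate anti-periplanar to the C6–C10 bond. The alkoxide can add to the neighbouring spiro-epoxide or displace the mesylate, or the epoxide may open prematurely and release a second base that epimerises C7 or eliminates the C8 silyloxy group. The fallback removes the electrophile next to the alkoxide. It sets out from 18 and comes back at 22:
- dihydroxylation of the methylidene group (OsO4 cat., N-methylmorpholine N-oxide) gives the triol mesylate F1;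
- its 4,15-diol is closed to the acetonide F2 (2,2-dimethoxypropane, pyridinium p-toluenesulfonate);
- the same KN(SiMe3)2 fragmentation gives the cyclodecenone acetonide F3;
- 1,8-diazabicyclo[5.4.0]undec-7-ene then expels the C4 acetal oxygen from the C5 enolate with loss of acetone to give 22.

Step 9. Hydride may be delivered to the ring carbonyl or to the wrong face of the side-chain carbonyl, because chelate control over a quaternary centre whose two flanking groups differ only moderately is not assured. A wrong C1 configuration would turn into the Z alkene in step 13. The fallback sets C1 by catalyst control and C10 from C1. It sets out from 14 and comes back at 16: transfer hydrogenation of the side-chain ketone with RuCl(TsDPEN)(p-cymene) (one antipode, chosen for 1R) and HCO2H/Et3N gives the β-hydroxy ketone F4. Double deprotonation with LiN(i-Pr)2 and Fráter–Seebach-type methylation of the chelated dianion, anti to the C2 chain, then gives 16.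

Step 11. Ring closure onto a ketone flanked by a quaternary and a tertiary carbon may be slower than protodesilylation of the allylsilane, Lewis-acid-induced loss of the C8 silyloxy group, or fragmentation of the titanium alkoxide before work-up. The fallback replaces the Lewis acid by an organometallic addition under neutral conditions. It sets out from 17 and comes back at 18: bromodesilylation with N-bromosuccinimide gives the allylic bromide F5, and an intramolecular Barbier allylation with zinc dust in THF/aq. NH4Cl closes the same C5–C6 bond.

Step 15. Hydride may approach the wrong face of the C6 carbonyl, since the conformation of the ten-membered enone decides the outcome, and the hemiketal tautomer may dehydrate to a furan under the Lewis-acidic conditions. The fallback moves from substrate to reagent control. It sets out from 22 and comes back at 23: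
- silylation of O15 (TESCl, imidazole) gives the C15 triethylsilyl ether F6, which can no longer form the hemiketal;
- reduction with catecholborane and 3,3-diphenyl-1-methyltetrahydro-3H-pyrrolo[1,2-c][1,3,2]oxazaborole (Corey–Bakshi–Shibata catalyst, antipode chosen for 6R) gives the allylic alcohol F7;
- AcOH/THF/H2O removes the triethylsilyl group.

Step 4. Enantiofacial discrimination may be poorer on an α-substituted enone than on the parent cyclic enones, and equilibration of C7 to the trans isomer may be incomplete. The fallback replaces asymmetric catalysis by a resolution. It sets out from 7 and comes back at 9: borylation with an achiral ligand (1,2-bis(diphenylphosphino)benzene) and oxidation give 9 together with its enantiomer, the (2S,3R)-hydroxy ketone F8. Candida antarctica lipase B and vinyl acetate should acetylate the (3R)-carbinol faster, giving the acetate F9 and leaving 9 to be separated.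

## Further compounds

F1 | step 13 | cis-fused hydroazulene-4,6,15-triol C1 mesylate (C4 not defined) | C[C@@]12C[C@H](O[Si](C)(C)C(C)(C)C)[C@@H](CCO[Si](C)(C)C(C)(C)C)[C@]1(O)CC(O)(CO)CC[C@H]2OS(C)(=O)=O
F2 | step 13 | 4,15-O-isopropylidene acetal of F1 | C[C@@]12C[C@H](O[Si](C)(C)C(C)(C)C)[C@@H](CCO[Si](C)(C)C(C)(C)C)[C@]1(O)CC3(COC(C)(C)O3)CC[C@H]2OS(C)(=O)=O
F3 | step 13 | ten-membered (E)-cyclodec-1(10)-en-6-one with C4 spiro-dioxolane (4,15-O-isopropylidene) | CC(C)(C)[Si](C)(C)OCC[C@@H]1[C@@H](O[Si](C)(C)C(C)(C)C)C/C(C)=C/CCC2(COC(C)(C)O2)CC1=O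
F4 | step 9 | (2R,3S)-3-(TBSO)-2-[2-(TBSO)ethyl]-5-[(1R)-1-hydroxy-4-[(trimethylsilyl)methyl]pent-4-en-1-yl]cyclopentan-1-one (C10 not defined) | O=C1[C@H](CCO[Si](C)(C)C(C)(C)C)[C@@H](O[Si](C)(C)C(C)(C)C)CC1[C@H](O)CCC(=C)C[Si](C)(C)C
F5 | step 11 | (1R)-4-(bromomethyl)-1-[(1S,3R,4S)-4-(TBSO)-3-[2-(TBSO)ethyl]-1-methyl-2-oxocyclopentyl]pent-4-en-1-yl methanesulfonate | O=C1[C@H](CCO[Si](C)(C)C(C)(C)C)[C@@H](O[Si](C)(C)C(C)(C)C)C[C@@]1(C)[C@H](OS(C)(=O)=O)CCC(=C)CBr
F6 | step 15 | C15 triethylsilyl ether of 22 | CC(C)(C)[Si](C)(C)OCC[C@@H]1[C@@H](O[Si](C)(C)C(C)(C)C)C/C(C)=C/CC/C(CO[Si](CC)(CC)CC)=C/C1=O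
F7 | step 15 | C15 triethylsilyl ether of 23 (6R) | CC(C)(C)[Si](C)(C)OCC[C@@H]1[C@@H](O[Si](C)(C)C(C)(C)C)C/C(C)=C/CC/C(CO[Si](CC)(CC)CC)=C/[C@H]1O
F8 | step 4 | (2S,3R)-3-hydroxy-2-[2-(TBSO)ethyl]cyclopentan-1-one | O=C1[C@@H](CCO[Si](C)(C)C(C)(C)C)[C@H](O)CC1
F9 | step 4 | (2S,3R)-3-acetoxy-2-[2-(TBSO)ethyl]cyclopentan-1-one | O=C1[C@@H](CCO[Si](C)(C)C(C)(C)C)[C@H](OC(C)=O)CC1
A1 | alternative 1 | eleven-membered macrolactone (O6 acylated by C15; C4 methylidene, C6 vinyl, C7 3-(TBSO)prop-1-en-2-yl, C8 OTBS) | C=C(CO[Si](C)(C)C(C)(C)C)[C@@H]1[C@@H](O[Si](C)(C)C(C)(C)C)C/C(C)=C/CCC(=C)C(=O)O[C@@H]1C=C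
A2 | alternative 1 | ten-membered carbocycle bridged by the C15–O6 butenolide | C=C(CO[Si](C)(C)C(C)(C)C)[C@@H]1[C@@H](O[Si](C)(C)C(C)(C)C)C/C(C)=C/CC/C2=C/[C@H]1OC2=O
A3 | alternative 2 | trans-fused γ-lactone with C6 aldehyde on C7 and C5 alkenyl iodide chain (C15 p-methoxybenzyl ether) | O=C[C@@H]1CC(=O)O[C@H]1C/C(C)=C/CC/C(COCc1ccc(OC)cc1)=C/I
A4 | alternative 2 | ten-membered C6 allylic alcohol fused to the saturated lactone | O=C1O[C@H]2C/C(C)=C/CC/C(COCc3ccc(OC)cc3)=C/[C@@H](O)[C@@H]2C1
A5 | alternative 3 | thirteen-membered cyclic C6–O–C13 diallyl ether (C7=C11 geometry left open) | O1CC(CO[Si](C)(C)C(C)(C)C)=C[C@@H](O[Si](C)(C)C(C)(C)C)C/C(C)=C/CC/C(CO[Si](c2ccccc2)(c2ccccc2)C(C)(C)C)=C/C1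
A6 | alternative 3 | ten-membered 1(10),4-dien-6-ol with the C7 2-propenyl unit | C=C(CO[Si](C)(C)C(C)(C)C)[C@@H]1[C@@H](O[Si](C)(C)C(C)(C)C)C/C(C)=C/CC/C(CO[Si](c2ccccc2)(c2ccccc2)C(C)(C)C)=C/[C@H]1O
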